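**Retrosynthetic overview**
- The target comes from desilylation and hydroxyl-directed reduction of the C5 ketone of a 6-hydroxy-6-(silyloxymethyl)-5-oxocyclohex-2-ene-1,4-diyl dibenzoate.
- That cyclohexenone comes from a catalytic, enantiotopic-group-selective α-ketol ring expansion (five- to six-membered ring) of a meso 2-acyl-2-hydroxycyclopent-4-ene-1,3-diyl dibenzoate. This step makes the six-membered ring, the C6 carbinol and the absolute configuration.
- The meso ketol comes from ketohydroxylation of an exocyclic alkene, after benzoylation of a cis-1,3-diol obtained by singlet-oxygen addition and reduction of a fulvene.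
- The fulvene comes from cyclopentadiene and (tert-butyldimethylsilyloxy)acetaldehyde.
- Ring order: the five-membered carbocycle comes with cyclopentadiene; a transient dioxabicyclo[2.2.1] peroxide ring sets the cis-dioxygen pattern; the six-membered ring is formed last by ring expansion.

Assumption: the two alkylidene-cyclopentene intermediates that are chiral only through their unsymmetrical exocyclic alkene are racemic and drawn as one enantiomer; both enantiomers converge on the same meso ketol.

Step 1
Reactants: 1 cyclopenta-1,3-diene; 2 (tert-butyldimethylsilyloxy)acetaldehyde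
Product: 3 5-[2-(tert-butyldimethylsilyloxy)ethylidene]cyclopenta-1,3-diene
Conditions: pyrrolidine (1.5 equiv), MeOH, 0 °C to rt; then AcOH
Reagents that add atoms: none
Why: Pyrrolidine-mediated fulvene condensation (Thiele/Stone–Little type), in which cyclopentadienide adds to the iminium of the aldehyde and the amine is eliminated; no stereocenter is formed.

Step 2
Reactants: 3 5-[2-(tert-butyldimethylsilyloxy)ethylidene]cyclopenta-1,3-diene
Product: 5 cis-2-[2-(tert-butyldimethylsilyloxy)ethylidene]cyclopent-4-ene-1,3-diol (racemic), via fulvene endoperoxide 4 (not isolated)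
Conditions: O2, visible light, tetraphenylporphyrin (cat.), CH2Cl2/MeOH, −78 °C; then thiourea, −78 °C to rt
Reagents that add atoms: oxygen (as singlet O2), O=O
Why: Singlet-oxygen [4+2] cycloaddition across the ring diene gives the bicyclic endoperoxide, and thiourea cleaves its O–O bond before it can rearrange, so both C–O bonds sit on one face (cis-diol).

Step 3
Reactants: 5 cis-2-[2-(tert-butyldimethylsilyloxy)ethylidene]cyclopent-4-ene-1,3-diol
Product: 6 cis-2-[2-(tert-butyldimethylsilyloxy)ethylidene]cyclopent-4-ene-1,3-diyl dibenzoate (racemic)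
Conditions: BzCl (2.4 equiv), pyridine, DMAP (cat.), CH2Cl2, 0 °C
Reagents that add atoms: benzoyl chloride, O=C(Cl)c1ccccc1
Why: DMAP-catalysed acylation of the two secondary allylic alcohols, the only free hydroxyls, places the benzoates on the future C1 and C4 oxygens without touching a stereocenter.

Step 4
Reactants: 6 cis-2-[2-(tert-butyldimethylsilyloxy)ethylidene]cyclopent-4-ene-1,3-diyl dibenzoate
Product: 7 meso-(1R,3S)-2-hydroxy-2-[2-(tert-butyldimethylsilyloxy)acetyl]cyclopent-4-ene-1,3-diyl dibenzoate
Conditions: RuCl3 (1 mol%), KHSO5 (as 2KHSO5·KHSO4·K2SO4, 5 equiv), NaHCO3, EtOAc/MeCN/H2O, rt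
Reagents that add atoms: potassium peroxymonosulfate (KHSO5), [K+].[O-]S(=O)(=O)OO
Why: RuO4-catalysed ketohydroxylation of the trisubstituted exocyclic alkene (the ring alkene is only disubstituted and carries two allylic benzoates) adds from the face opposite both benzoates, so the tertiary OH is trans to them and the CH carbon becomes the ketone; either enantiomer of 6 gives the same meso ketol.

Step 5
Reactants: 7 meso-(1R,3S)-2-hydroxy-2-[2-(tert-butyldimethylsilyloxy)acetyl]cyclopent-4-ene-1,3-diyl dibenzoate
Product: 8 (1S,4R,6R)-6-hydroxy-6-[(tert-butyldimethylsilyloxy)methyl]-5-oxocyclohex-2-ene-1,4-diyl dibenzoate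
Conditions: Cu(OTf)2 (10 mol%), tBu-box [2,2'-(propane-2,2-diyl)bis(4-tert-butyl-4,5-dihydrooxazole)] (11 mol%; the enantiomer that gives 8), CH2Cl2, 0 °C to rt
Reagents that add atoms: none
Why: Proposed new method: enantiotopic-group-selective α-ketol (acyloin) ring expansion, in which the tertiary OH and the ketone of meso 7 bind divalent copper as a five-membered chelate (O–C–C=O syn-periplanar) that holds the two CH(OBz) ring carbons above and below the chelate plane in different quadrants of the C2-symmetric ligand, so that only the S-configured one slides with retention onto the ketone carbon; that carbon becomes C6 with its new OH on the face of the old OH (trans to both benzoates) and the old carbinol carbon becomes the C5 ketone, the ligand enantiomer that favours this migration being chosen after a first run; the closest known reactions are Lewis-acid α-ketol ring expansions of 1-acylcycloalkanols and catalytic enantioselective acyloin rearrangements of prochiral α-ketols, neither of which has been used to choose between two enantiotopic migrating carbons of a meso substrate.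

Step 6
Reactants: 8 (1S,4R,6R)-6-hydroxy-6-[(tert-butyldimethylsilyloxy)methyl]-5-oxocyclohex-2-ene-1,4-diyl dibenzoate
Product: 9 (1S,4R,6R)-6-hydroxy-6-(hydroxymethyl)-5-oxocyclohex-2-ene-1,4-diyl dibenzoate
Conditions: HF (48% aq.), MeCN, 0 °C; pH 7 buffer work-up
Reagents that add atoms: none
Why: Acidic fluoride desilylation of the primary silyl ether (Si–F bond formation) avoids the base that would enolise the ketone toward C4 or move a benzoate onto the new primary alcohol, so all stereocenters are kept.

Step 7
Reactants: 9 (1S,4R,6R)-6-hydroxy-6-(hydroxymethyl)-5-oxocyclohex-2-ene-1,4-diyl dibenzoate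
Product: 10 (1S,4R,5S,6S)-5,6-dihydroxy-6-(hydroxymethyl)cyclohex-2-ene-1,4-diyl dibenzoate
Conditions: Me4NBH(OAc)3, MeCN/AcOH (1:1), −20 °C; pH 7 buffer work-up
Reagents that add atoms: none
Why: Saksena–Evans hydroxyl-directed reduction, in which the primary CH2OH exchanges onto boron and delivers hydride through a six-membered transition state to the ketone face it sits on (syn to both benzoates), so the new C5–OH is cis to the C6–OH and trans to the C4 benzoate (5S); the reagent does not reduce the benzoates.

**Compound list**
1 | cyclopenta-1,3-diene | C1=CCC=C1 | starting material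
2 | (tert-butyldimethylsilyloxy)acetaldehyde | O=CCO[Si](C)(C)C(C)(C)C | starting material
3 | 5-[2-(tert-butyldimethylsilyloxy)ethylidene]cyclopenta-1,3-diene (6-(silyloxymethyl)fulvene) | C1=CC(=CCO[Si](C)(C)C(C)(C)C)C=C1 | intermediate
4 | 7-[2-(tert-butyldimethylsilyloxy)ethylidene]-2,3-dioxabicyclo[2.2.1]hept-5-ene (fulvene endoperoxide; racemic, one enantiomer drawn) | O1[C@H]2C=C[C@@H](O1)/C2=C/CO[Si](C)(C)C(C)(C)C | intermediate
5 | cis-2-[2-(tert-butyldimethylsilyloxy)ethylidene]cyclopent-4-ene-1,3-diol (racemic, one enantiomer drawn) | O[C@H]1C=C[C@@H](O)/C1=C/CO[Si](C)(C)C(C)(C)C | intermediate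
6 | cis-2-[2-(tert-butyldimethylsilyloxy)ethylidene]cyclopent-4-ene-1,3-diyl dibenzoate (racemic, one enantiomer drawn) | O=C(O[C@H]1C=C[C@@H](OC(=O)c2ccccc2)/C1=C/CO[Si](C)(C)C(C)(C)C)c1ccccc1 | intermediate
7 | meso-(1R,3S)-2-hydroxy-2-[2-(tert-butyldimethylsilyloxy)acetyl]cyclopent-4-ene-1,3-diyl dibenzoate (benzoates cis to each other and to the acyl group, tertiary OH on the other face) | O=C(O[C@H]1C=C[C@@H](OC(=O)c2ccccc2)[C@@]1(O)C(=O)CO[Si](C)(C)C(C)(C)C)c1ccccc1 | intermediate
8 | (1S,4R,6R)-6-hydroxy-6-[(tert-butyldimethylsilyloxy)methyl]-5-oxocyclohex-2-ene-1,4-diyl dibenzoate | O=C(O[C@H]1C=C[C@@H](OC(=O)c2ccccc2)C(=O)[C@@]1(O)CO[Si](C)(C)C(C)(C)C)c1ccccc1 | intermediate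
9 | (1S,4R,6R)-6-hydroxy-6-(hydroxymethyl)-5-oxocyclohex-2-ene-1,4-diyl dibenzoate | O=C(O[C@H]1C=C[C@@H](OC(=O)c2ccccc2)C(=O)[C@@]1(O)CO)c1ccccc1 | intermediate
10 | (1S,4R,5S,6S)-5,6-dihydroxy-6-(hydroxymethyl)cyclohex-2-ene-1,4-diyl dibenzoate (CNP0212417.1) | O=C(O[C@H]1C=C[C@@H](OC(=O)c2ccccc2)[C@H](O)[C@@]1(O)CO)c1ccccc1 | target

**Summary**
Total step count: 7. Longest linear sequence: 7.

The three steps most likely to fail:

Step 5 (the new ring expansion). The catalyst may discriminate poorly between the two enantiotopic carbons. The Lewis acid may also enolise the β,γ-unsaturated ketone product. Fallback: from 7, BF3·OEt2 in CH2Cl2 at 0 °C (ordinary Lewis-acid α-ketol ring expansion without a chiral catalyst) gives 8 as the racemate, that is 8 mixed with its enantiomer (1R,4S,6S)-6-hydroxy-6-[(tert-butyldimethylsilyloxy)methyl]-5-oxocyclohex-2-ene-1,4-diyl dibenzoate F1. Preparative SFC on a chiral stationary phase removes F1, and the route is rejoined at 8.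

Step 2 (fulvene endoperoxide). The endoperoxide 4 rearranges above about −30 °C and thiourea is slow in the cold, so the diol yield may be low. Fallback: from 3, photooxygenate as before but add Et3N at −78 °C instead of thiourea (Kornblum–DeLaMare rearrangement of 4). This gives the hydroxy dienone 4-hydroxy-5-[2-(tert-butyldimethylsilyloxy)ethylidene]cyclopent-2-en-1-one F2 as an E/Z mixture. Luche reduction (NaBH4, CeCl3·7H2O, MeOH, −78 °C) then reduces its ketone 1,2 and cis to the existing OH. Both geometric isomers give racemic 5, where the route is rejoined.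

Step 4 (ketohydroxylation). RuO4 may also attack the ring alkene or cleave the exocyclic one. Fallback: from 6, OsO4 (cat.) and N-methylmorpholine N-oxide in acetone/H2O dihydroxylate the exocyclic alkene anti to the benzoates. This gives the diol 2-hydroxy-2-[1-hydroxy-2-(tert-butyldimethylsilyloxy)ethyl]cyclopent-4-ene-1,3-diyl dibenzoate F3. Dess–Martin periodinane in CH2Cl2 then oxidises only the secondary alcohol, and the route is rejoined at 7.

Further compounds
F1 | step 5 | (1R,4S,6S)-6-hydroxy-6-[(tert-butyldimethylsilyloxy)methyl]-5-oxocyclohex-2-ene-1,4-diyl dibenzoate (enantiomer of 8) | O=C(O[C@@H]1C=C[C@H](OC(=O)c2ccccc2)C(=O)[C@]1(O)CO[Si](C)(C)C(C)(C)C)c1ccccc1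
F2 | step 2 | (E/Z)-4-hydroxy-5-[2-(tert-butyldimethylsilyloxy)ethylidene]cyclopent-2-en-1-one (racemic; Z isomer of one enantiomer drawn) | O=C1C=C[C@@H](O)/C1=C/CO[Si](C)(C)C(C)(C)C
F3 | step 4 | 2-hydroxy-2-[1-hydroxy-2-(tert-butyldimethylsilyloxy)ethyl]cyclopent-4-ene-1,3-diyl dibenzoate (racemic, one enantiomer drawn; ring OH trans to both benzoates) | O=C(O[C@H]1C=C[C@@H](OC(=O)c2ccccc2)[C@@]1(O)[C@H](O)CO[Si](C)(C)C(C)(C)C)c1ccccc1
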